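**Strategy.** Germacrane numbering is used (C6–O1 and C7–C11 join the lactone to the carbocycle). The route rests on removing the propionate unit O1–C12–C11 from the C6–C7 edge of the lactone ring. The key step puts it back by a double allylic transposition run in one flask: the O5-propionate of a 4,15-epoxy-6-ene undergoes Ireland–Claisen rearrangement (C7–C11), and the carboxylate so released opens the new vinyl epoxide in an SN2′ fashion under Pd(PPh3)4 (O1–C6). This exploits the array C15(OH)–C4=C5–C6(O) next to the lactone ring, which is the signature of a 4,15-epoxide. The ten-membered ring is closed afterwards by metathesis at C1=C10.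

Key step: step 5

Remark: atoms are numbered C1=C10(C14H3), C2, C3, C4(C15H2OH)=C5, C6–O1, C7, C8–O, C9, C11(C13H3)–C12(=O); compounds 4, 15, 17 and 18 are taken as commercial.

Step 1
Reactants: 1 2,3-dibromoprop-1-ene; 2 allylmagnesium bromide
Product: 3 2-bromohexa-1,5-diene
Conditions: Et2O, 0 → 23 °C
Reagents that add atoms: none
Why: Allyl–allyl coupling of a Grignard reagent with an allylic bromide (SN2/SN2′), in which the vinylic C–Br bond is inert; no stereocentre is formed.

Step 2
Reactants: 3 2-bromohexa-1,5-diene; 4 (2E)-4,4-dimethoxybut-2-enal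
Product: 6 rac-(2E)-1,1-dimethoxy-5-methylidenenona-2,8-dien-4-ol, via hexa-1,5-dien-2-yllithium 5 (not isolated)
Conditions: t-BuLi (2 equiv), Et2O, −78 °C; then 4, −78 °C; H2O
Reagents that add atoms: none
Why: Bromine–lithium exchange followed by 1,2-addition of the alkenyllithium to the enal carbonyl group builds the C4–C5 bond, and the carbinol centre C5 forms as a racemate that step 3 resolves.

Step 3
Reactants: 6 rac-(2E)-1,1-dimethoxy-5-methylidenenona-2,8-dien-4-ol
Product: 7 (1R,2E)-1-[(2S)-2-(but-3-en-1-yl)oxiran-2-yl]-4,4-dimethoxybut-2-en-1-ol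
Conditions: Ti(OiPr)4 (cat.), D-(−)-diisopropyl tartrate, t-BuOOH (0.6 equiv), 4 Å molecular sieves, CH2Cl2, −20 °C
Reagents that add atoms: tert-butyl hydroperoxide, CC(C)(C)OO
Why: Sharpless asymmetric epoxidation run as a kinetic resolution: with the D-(−)-tartrate the (R)-carbinol should be epoxidised at its 1,1-disubstituted allylic olefin on the face that gives the erythro (4S,5R) epoxy alcohol, while the (S)-enantiomer is left behind and the electron-poor, mismatched acetal-bearing olefin should not compete.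

Step 4
Reactants: 7 (1R,2E)-1-[(2S)-2-(but-3-en-1-yl)oxiran-2-yl]-4,4-dimethoxybut-2-en-1-ol
Product: 8 (1R,2E)-1-[(2S)-2-(but-3-en-1-yl)oxiran-2-yl]-4,4-dimethoxybut-2-en-1-yl propanoate
Conditions: (EtCO)2O, Et3N, DMAP (cat.), CH2Cl2, 0 → 23 °C
Reagents that add atoms: propionic anhydride, CCC(=O)OC(=O)CC
Why: DMAP-catalysed acyl transfer to the secondary alcohol installs the propionate that will become O1–C12–C11(C13); no stereocentre is touched.

Step 5
Reactants: 8 (1R,2E)-1-[(2S)-2-(but-3-en-1-yl)oxiran-2-yl]-4,4-dimethoxybut-2-en-1-yl propanoate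
Product: 12 (3S,4S,5R)-4-(dimethoxymethyl)-5-[(1Z)-2-(hydroxymethyl)hexa-1,5-dien-1-yl]-3-methyloxolan-2-one, via silyl ketene acetal 9 (not isolated), via silyl ester 10 (not isolated), via carboxylic acid 11 (not isolated)
Conditions: LiN(iPr)2, THF–DMPU 4:1, −78 °C; Me3SiCl/Et3N, −78 → 40 °C; MeOH, 23 °C; then Pd(PPh3)4 (5 mol %), 23 °C
Reagents that add atoms: none
Why: Enolisation in THF–DMPU gives (Z)-silyl ketene acetal 9, which rearranges through a chair transition state with the bulky C4 equatorial (Ireland–Claisen rearrangement): C7–C11 forms on the face from which O5 leaves, so C5 (R) is relayed to C7 (R), the ketene acetal geometry sets C11 (S, also the thermodynamically preferred epimer) and the olefin moves to C5=C6 (E). Methanolysis of silyl ester 10 frees acid 11, now a vinyl epoxide, which Pd(PPh3)4 ionises anti to the C4–O bond; the carboxylate attacks C6 of the allyl palladium alkoxide anti to the metal, the closest known reaction type being the zerovalent-palladium-catalysed 1,4-addition of carboxylic acids to vinyl epoxides (Tsuji–Trost). The lactone ring closes in the 5-exo mode at C6 (attack at C4 would need a seven-membered ring), and the same event shifts the olefin to C4=C5 and uncovers the C15 hydroxyl. Because ionisation and attack are both anti, O1 enters C6 on the face from which the epoxide oxygen leaves (net syn SN2′), so C6 (R) is controlled by the 4S centre. The step needs the trans ring fusion and the C4=C5 geometry (C15 cis to C6) to arise together: with the erythro (4S,5R) substrate the rotamer that places the small epoxide CH2 inside gives both, whereas the other rotamer would have to close a cis-fused lactone. Chemoselectivity rests on the order of events, since the epoxide is not allylic until the rearrangement has taken place and the catalyst is added only then.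

Step 6
Reactants: 12 (3S,4S,5R)-4-(dimethoxymethyl)-5-[(1Z)-2-(hydroxymethyl)hexa-1,5-dien-1-yl]-3-methyloxolan-2-one
Product: 13 (3S,4S,5R)-5-[(1Z)-2-{[tert-butyl(diphenyl)silyl]oxymethyl}hexa-1,5-dien-1-yl]-4-(dimethoxymethyl)-3-methyloxolan-2-one
Conditions: t-BuPh2SiCl, imidazole, CH2Cl2, 23 °C
Reagents that add atoms: tert-butyl(chloro)diphenylsilane, CC(C)(C)[Si](Cl)(c1ccccc1)c1ccccc1
Why: Imidazole-promoted silylation of the primary allylic alcohol masks O15 so that O8 can later be acylated alone.

Step 7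
Reactants: 13 (3S,4S,5R)-5-[(1Z)-2-{[tert-butyl(diphenyl)silyl]oxymethyl}hexa-1,5-dien-1-yl]-4-(dimethoxymethyl)-3-methyloxolan-2-one
Product: 14 (2R,3S,4S)-2-[(1Z)-2-{[tert-butyl(diphenyl)silyl]oxymethyl}hexa-1,5-dien-1-yl]-4-methyl-5-oxooxolane-3-carbaldehyde
Conditions: pyridinium p-toluenesulfonate (cat.), acetone–H2O 10:1, 45 °C
Reagents that add atoms: water, O
Why: Mild acid-catalysed acetal hydrolysis frees the C8 aldehyde; the silyl ether should survive, and C7, now enolisable, already holds the thermodynamically preferred all-trans arrangement on the lactone.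

Step 8
Reactants: 14 (2R,3S,4S)-2-[(1Z)-2-{[tert-butyl(diphenyl)silyl]oxymethyl}hexa-1,5-dien-1-yl]-4-methyl-5-oxooxolane-3-carbaldehyde; 15 2-methylallylboronic acid pinacol ester
Product: 16 (3S,4R,5R)-5-[(1Z)-2-{[tert-butyl(diphenyl)silyl]oxymethyl}hexa-1,5-dien-1-yl]-4-[(1S)-1-hydroxy-3-methylbut-3-en-1-yl]-3-methyloxolan-2-one
Conditions: (S)-TRIP [(S)-3,3′-bis(2,4,6-triisopropylphenyl)-1,1′-binaphthyl-2,2′-diyl hydrogen phosphate, 5 mol %], 4 Å molecular sieves, toluene, −30 °C
Reagents that add atoms: none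
Why: Chiral phosphoric acid-catalysed allylboration through a closed chair transition state forms C8–C9; the catalyst enantiomer that directs the 2-methylallyl group to the Si face of the aldehyde (expected to be S) should set C8 as S (8α-O) under catalyst control.

Step 9
Reactants: 17 (tert-butyldimethylsilyloxy)acetaldehyde; 18 ethyl 2-(triphenylphosphoranylidene)propanoate
Product: 19 ethyl (2E)-4-[tert-butyl(dimethyl)silyl]oxy-2-methylbut-2-enoate
Conditions: CH2Cl2, 23 °C
Reagents that add atoms: none
Why: Wittig olefination with a stabilised α-methyl ylide, which should give the (E)-trisubstituted enoate.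

Step 10
Reactants: 19 ethyl (2E)-4-[tert-butyl(dimethyl)silyl]oxy-2-methylbut-2-enoate
Product: 20 (2E)-4-[tert-butyl(dimethyl)silyl]oxy-2-methylbut-2-enoic acid
Conditions: LiOH, THF–H2O, 23 °C; then 1 M HCl to pH 4
Reagents that add atoms: lithium hydroxide, [Li+].[OH-]
Why: Saponification of the ethyl ester; the primary silyl ether should survive aqueous LiOH at ambient temperature.

Step 11
Reactants: 16 (3S,4R,5R)-5-[(1Z)-2-{[tert-butyl(diphenyl)silyl]oxymethyl}hexa-1,5-dien-1-yl]-4-[(1S)-1-hydroxy-3-methylbut-3-en-1-yl]-3-methyloxolan-2-one; 20 (2E)-4-[tert-butyl(dimethyl)silyl]oxy-2-methylbut-2-enoic acid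
Product: 21 8-O-[(2E)-4-(tert-butyldimethylsilyloxy)-2-methylbut-2-enoyl] ester of 16
Conditions: 2,4,6-trichlorobenzoyl chloride, Et3N, toluene, 23 °C; then 16, DMAP
Reagents that add atoms: none
Why: Yamaguchi esterification through the mixed anhydride acylates the hindered secondary 8-hydroxyl with retention at C8 and without isomerising the enoate.

Step 12
Reactants: 21 8-O-[(2E)-4-(tert-butyldimethylsilyloxy)-2-methylbut-2-enoyl] ester of 16
Product: 22 15-O-tert-butyldiphenylsilyl-4′-O-tert-butyldimethylsilyl ether of the target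
Conditions: second-generation Hoveyda–Grubbs catalyst (10 mol %), toluene (1 mM), 80 °C
Reagents that add atoms: none
Why: Ring-closing olefin metathesis between the vinyl group (C1) and the 1,1-disubstituted olefin (C10) releases ethene; in a ten-membered ring that already holds the ring-trans C4=C5 olefin and the trans-fused lactone, the new trisubstituted olefin should form in the ring-cis (Z) geometry.

Step 13
Reactants: 22 15-O-tert-butyldiphenylsilyl-4′-O-tert-butyldimethylsilyl ether of the target
Product: 23 (3S,3aR,4S,6Z,10Z,11aR)-10-(hydroxymethyl)-3,6-dimethyl-2-oxo-2,3,3a,4,5,8,9,11a-octahydrocyclodeca[b]furan-4-yl (2E)-4-hydroxy-2-methylbut-2-enoate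
Conditions: Bu4NF, AcOH, THF, 0 → 23 °C
Reagents that add atoms: none
Why: Fluoride-mediated cleavage of both silyl ethers, buffered with AcOH so that the lactone and the enoate ester should stay in place.

**Compound list**

1 | 2,3-dibromoprop-1-ene | C=C(Br)CBr | starting material
2 | allylmagnesium bromide | C=CC[Mg]Br | starting material
3 | 2-bromohexa-1,5-diene | C=CCCC(Br)=C | intermediate
4 | (2E)-4,4-dimethoxybut-2-enal | COC(OC)/C=C/C=O | starting material
5 | hexa-1,5-dien-2-yllithium | [Li]C(=C)CCC=C | intermediate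
6 | rac-(2E)-1,1-dimethoxy-5-methylidenenona-2,8-dien-4-ol | C=CCCC(=C)C(O)/C=C/C(OC)OC | intermediate
7 | (1R,2E)-1-[(2S)-2-(but-3-en-1-yl)oxiran-2-yl]-4,4-dimethoxybut-2-en-1-ol | C=CCC[C@]1(CO1)[C@H](O)/C=C/C(OC)OC | intermediate
8 | (1R,2E)-1-[(2S)-2-(but-3-en-1-yl)oxiran-2-yl]-4,4-dimethoxybut-2-en-1-yl propanoate | C=CCC[C@]1(CO1)[C@H](OC(=O)CC)/C=C/C(OC)OC | intermediate
9 | (Z)-O-trimethylsilyl ketene acetal of 8 (methyl cis to OSiMe3) | C=CCC[C@]1(CO1)[C@H](O/C(=C/C)O[Si](C)(C)C)/C=C/C(OC)OC | intermediate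
10 | trimethylsilyl (2S,3R,4E)-5-[(2R)-2-(but-3-en-1-yl)oxiran-2-yl]-3-(dimethoxymethyl)-2-methylpent-4-enoate | C[Si](C)(C)OC(=O)[C@@H](C)[C@H](C(OC)OC)/C=C/[C@@]1(CO1)CCC=C | intermediate
11 | (2S,3R,4E)-5-[(2R)-2-(but-3-en-1-yl)oxiran-2-yl]-3-(dimethoxymethyl)-2-methylpent-4-enoic acid | OC(=O)[C@@H](C)[C@H](C(OC)OC)/C=C/[C@@]1(CO1)CCC=C | intermediate
12 | (3S,4S,5R)-4-(dimethoxymethyl)-5-[(1Z)-2-(hydroxymethyl)hexa-1,5-dien-1-yl]-3-methyloxolan-2-one | C=CCC/C(CO)=C/[C@H]1OC(=O)[C@@H](C)[C@@H]1C(OC)OC | intermediate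
13 | 15-O-tert-butyldiphenylsilyl ether of 12 | C=CCC/C(CO[Si](c1ccccc1)(c1ccccc1)C(C)(C)C)=C/[C@H]2OC(=O)[C@@H](C)[C@@H]2C(OC)OC | intermediate
14 | (2R,3S,4S)-2-[(1Z)-2-{[tert-butyl(diphenyl)silyl]oxymethyl}hexa-1,5-dien-1-yl]-4-methyl-5-oxooxolane-3-carbaldehyde | C=CCC/C(CO[Si](c1ccccc1)(c1ccccc1)C(C)(C)C)=C/[C@H]2OC(=O)[C@@H](C)[C@@H]2C=O | intermediate
15 | 2-methylallylboronic acid pinacol ester | CC(=C)CB1OC(C)(C)C(C)(C)O1 | starting material
16 | (3S,4R,5R)-5-[(1Z)-2-{[tert-butyl(diphenyl)silyl]oxymethyl}hexa-1,5-dien-1-yl]-4-[(1S)-1-hydroxy-3-methylbut-3-en-1-yl]-3-methyloxolan-2-one | C=CCC/C(CO[Si](c1ccccc1)(c1ccccc1)C(C)(C)C)=C/[C@H]2OC(=O)[C@@H](C)[C@@H]2[C@@H](O)CC(C)=C | intermediate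
17 | (tert-butyldimethylsilyloxy)acetaldehyde | O=CCO[Si](C)(C)C(C)(C)C | starting material
18 | ethyl 2-(triphenylphosphoranylidene)propanoate | CCOC(=O)C(C)=P(c1ccccc1)(c1ccccc1)c1ccccc1 | starting material
19 | ethyl (2E)-4-[tert-butyl(dimethyl)silyl]oxy-2-methylbut-2-enoate | CCOC(=O)/C(C)=C/CO[Si](C)(C)C(C)(C)C | intermediate
20 | (2E)-4-[tert-butyl(dimethyl)silyl]oxy-2-methylbut-2-enoic acid | OC(=O)/C(C)=C/CO[Si](C)(C)C(C)(C)C | intermediate
21 | 8-O-[(2E)-4-(tert-butyldimethylsilyloxy)-2-methylbut-2-enoyl] ester of 16 (C8 S) | C=CCC/C(CO[Si](c1ccccc1)(c1ccccc1)C(C)(C)C)=C/[C@H]2OC(=O)[C@@H](C)[C@@H]2[C@@H](OC(=O)/C(C)=C/CO[Si](C)(C)C(C)(C)C)CC(C)=C | intermediate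
22 | bis-silyl ether of the target (15-O-SiPh2tBu and 4′-O-SiMe2tBu; ring olefins 1(10)Z and 4,5 ring-trans) | C/C1=C/CC/C(CO[Si](c3ccccc3)(c3ccccc3)C(C)(C)C)=C/[C@H]2OC(=O)[C@@H](C)[C@@H]2[C@@H](OC(=O)/C(C)=C/CO[Si](C)(C)C(C)(C)C)C1 | intermediate
23 | (3S,3aR,4S,6Z,10Z,11aR)-10-(hydroxymethyl)-3,6-dimethyl-2-oxo-2,3,3a,4,5,8,9,11a-octahydrocyclodeca[b]furan-4-yl (2E)-4-hydroxy-2-methylbut-2-enoate | C/C1=C/CC/C(CO)=C/[C@H]2OC(=O)[C@@H](C)[C@@H]2[C@@H](OC(=O)/C(C)=C/CO)C1 | target

**Step count.** Total: 13 steps. Longest linear sequence: 11 steps (steps 1–8, 11, 12, 13); steps 9 and 10 make the side-chain acid.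

**Steps most likely to fail**

- **Step 5 (key step).** What may go wrong: the vinyl epoxide may ionise through the other rotamer, which ties a cis ring fusion to the wrong C4=C5 geometry. The catalyst may also re-ionise the allylic lactone once formed and scramble C6. The amide base may attack the epoxide before silylation is complete. Fallback, from 8 back to 12: the rearrangement is run alone with an aqueous acidic work-up and carboxylic acid 11 is isolated. Iodolactonisation (I2, NaHCO3, MeCN, 0 °C, equilibrating conditions) then forms O1–C6 anti to iodine at C5 and should give the trans-disubstituted iodo epoxy lactone F1. Zinc dust with NH4Cl in EtOH eliminates iodide against the epoxide oxygen in an anti sense, which opens the 4,15-epoxide and should give 12 with the same olefin geometry.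

- **Step 12 (ring closure).** What may go wrong: cross metathesis at the vinyl group may outrun closure of the strained ten-membered ring, and the catalyst may fail to engage the 1,1-disubstituted olefin. Fallback, from 14 back to 22: D-proline-catalysed aldol addition of acetone to 14 (acetone–DMSO, 23 °C) gives the 8S β-hydroxy methyl ketone F2. Yamaguchi esterification of F2 with 20 gives keto ester F3. One equivalent of Mo(=CHCMe2Ph)(=N-2,6-iPr2C6H3)[OCMe(CF3)2]2 in benzene first exchanges with the vinyl group, and the new alkylidene at C1 then olefinates the C10 ketone within the molecule. This alkylidene-mediated carbonyl olefination is irreversible and should form C1=C10 and give 22.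

- **Step 8 (C8 stereocentre).** What may go wrong: the catalyst may not override the facial bias of the α-branched aldehyde, and the aldehyde may lose the lactone carboxylate by β-elimination while it waits. Fallback, from 14 back to 21: the enantiomeric catalyst (R)-TRIP is used so that catalyst and substrate work in the same sense, which should give the 8R alcohol F4. Mitsunobu esterification of F4 with 20 (PPh3, diisopropyl azodicarboxylate, toluene, 0 °C) inverts C8 and gives 21 directly.

Further compounds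
F1 | step 5 | iodo epoxy lactone: lactone ring of 12 with C5 saturated and carrying iodine anti to O1, 4,15-epoxide still closed | C=CCC[C@]1(CO1)[C@@H](I)[C@H]2OC(=O)[C@@H](C)[C@@H]2C(OC)OC
F2 | step 12 | 8S β-hydroxy methyl ketone: analogue of 16 with C10 as a ketone (C9H2–C(=O)–CH3) | C=CCC/C(CO[Si](c1ccccc1)(c1ccccc1)C(C)(C)C)=C/[C@H]2OC(=O)[C@@H](C)[C@@H]2[C@@H](O)CC(C)=O
F3 | step 12 | 8-O-[(2E)-4-(tert-butyldimethylsilyloxy)-2-methylbut-2-enoyl] ester of F2 | C=CCC/C(CO[Si](c1ccccc1)(c1ccccc1)C(C)(C)C)=C/[C@H]2OC(=O)[C@@H](C)[C@@H]2[C@@H](OC(=O)/C(C)=C/CO[Si](C)(C)C(C)(C)C)CC(C)=O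
F4 | step 8 | 8R epimer of alcohol 16 | C=CCC/C(CO[Si](c1ccccc1)(c1ccccc1)C(C)(C)C)=C/[C@H]2OC(=O)[C@@H](C)[C@@H]2[C@H](O)CC(C)=C
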